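**Retrosynthetic overview**
- The (2S)-flavan comes from its tris-silyl ether. That ether arises from a (2R)-2-aryl-2H-chromene-3-carbaldehyde by removing a temporary C3 formyl group: 1,4-hydrosilylation, then Tsuji–Wilkinson decarbonylation.
- Key disconnection: C3–C4 (ring-closing aldol condensation), made in the same flask as O1–C2 (oxa-Michael). This splits pyran ring C into a ring-A salicylaldehyde (C4 = CHO) and a ring-B cinnamaldehyde (C2 = β-carbon, C3 = α-carbon).
- Enabling feature: O1 (on C8a) and C4 (on C4a) are ortho neighbours on ring A. In the chain O1–C2–C3–C4, C2 is benzylic to ring B and C3 is an unsubstituted CH2. O1/C4 is therefore the donor/acceptor pair of a salicylaldehyde and C2/C3 the acceptor/donor pair of an enal, and the formyl activator on C3 can be removed without trace.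
- The 8-prenyl (not 6-prenyl) pattern is fixed earlier. Phloroglucinaldehyde is C-prenylated, then silylated at the two less hindered oxygens, so only the OH between CHO and prenyl stays free.
- Ring order: rings A and B are purchased. Ring C is the only ring formed, in the key step, which also sets the only stereocentre.

Key step: step 5

Remark: C2 of the target is S. The same spatial arrangement is named 2R in the chromene-3-carbaldehyde and in its silyl enol ether, because there the sp2 C3 outranks the aryl group in the CIP order. The sense of induction follows the accepted shielding model of the (S)-catalyst; the (R)-catalyst would be used if it proved opposite.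

**Step 1**
Reactants: 1 2,4,6-trihydroxybenzaldehyde
Product: 2 2,4,6-trihydroxy-3-(3-methylbut-2-en-1-yl)benzaldehyde
Conditions: prenyl bromide (1.0 equiv), KOH (1.0 equiv), H2O, 0 °C to rt
Reagents that add atoms: prenyl bromide, CC(C)=CCBr
Why: C-alkylation of the ambident phloroglucinolate anion by a soft allylic bromide in water, where hydrogen bonding masks the oxygens; C3 and C5 of 1 are equivalent, so only one mono-C-prenyl isomer can form, and one equivalent of bromide should hold back a second alkylation.

**Step 2**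
Reactants: 2 2,4,6-trihydroxy-3-(3-methylbut-2-en-1-yl)benzaldehyde
Product: 3 4,6-bis(tert-butyldimethylsilyloxy)-2-hydroxy-3-(3-methylbut-2-en-1-yl)benzaldehyde
Conditions: TBSCl (2.1 equiv), imidazole (2.2 equiv), CH2Cl2/DMF, 0 °C
Reagents that add atoms: tert-butyldimethylsilyl chloride, CC(C)(C)[Si](C)(C)Cl
Why: Site-selective silyl ether formation, in which the bulky chloride should take the para 4-OH and the less hindered ortho 6-OH, while the 2-OH, wedged between prenyl and formyl and hydrogen-bonded to C=O, stays free and thereby fixes the later 8-prenyl pattern.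

**Step 3**
Reactants: 4 3-hydroxy-5-methoxybenzaldehyde
Product: 5 3-(tert-butyldimethylsilyloxy)-5-methoxybenzaldehyde
Conditions: TBSCl (1.1 equiv), imidazole (1.2 equiv), CH2Cl2, rt
Reagents that add atoms: tert-butyldimethylsilyl chloride, CC(C)(C)[Si](C)(C)Cl
Why: Standard silyl protection of the single phenol, so that 3 alone offers a free OH in the key step and all three protecting groups can fall together at the end.

**Step 4**
Reactants: 5 3-(tert-butyldimethylsilyloxy)-5-methoxybenzaldehyde
Product: 6 (E)-3-[3-(tert-butyldimethylsilyloxy)-5-methoxyphenyl]prop-2-enal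
Conditions: Ph3P=CHCHO (1.1 equiv), PhMe, 80 °C
Reagents that add atoms: (triphenylphosphoranylidene)acetaldehyde, O=CC=P(c1ccccc1)(c1ccccc1)c1ccccc1
Why: Wittig olefination with the stabilised formyl ylide should give the two-carbon-homologated (E)-enal directly, and the small excess of ylide limits a second homologation.

**Step 5**
Reactants: 3 4,6-bis(tert-butyldimethylsilyloxy)-2-hydroxy-3-(3-methylbut-2-en-1-yl)benzaldehyde; 6 (E)-3-[3-(tert-butyldimethylsilyloxy)-5-methoxyphenyl]prop-2-enal (1.3 equiv)
Product: 9 (2R)-5,7-bis(tert-butyldimethylsilyloxy)-2-[3-(tert-butyldimethylsilyloxy)-5-methoxyphenyl]-8-(3-methylbut-2-en-1-yl)-2H-chromene-3-carbaldehyde, via oxa-Michael adduct 7 (not isolated), via aldol adduct 8 (not isolated)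
Conditions: (S)-2-[diphenyl(trimethylsilyloxy)methyl]pyrrolidine (20 mol %), 2-nitrobenzoic acid (20 mol %), 4 Å MS, PhMe, rt, dark
Reagents that add atoms: none
Why: This is the amine-catalysed domino oxa-Michael/aldol condensation (iminium–enamine cascade) that is well established for salicylaldehydes and cinnamaldehydes. The catalyst condenses with the unhindered enal 6 to an s-trans E-iminium ion, the only free phenol oxygen of 3 (the future O1) adds to its β-carbon (C2), and the resulting enamine, the catalyst-bound form of 7, attacks the ortho formyl carbon through C3, which forms the C3–C4 bond and closes the pyran ring in a favoured 6-(enolexo)-exo-trig aldol step to 8. Loss of water and hydrolysis of the iminium ion then release 9 and the catalyst. C2, the only stereocentre, is controlled by the CPh2(OSiMe3) group of the (S)-catalyst, which covers one face of the iminium ion so that O1 enters from the open face and gives the 2R chromene, i.e. the spatial arrangement of the 2S target. Because the oxa-Michael addition is reversible and the dehydration is not, mismatched C2 epimers and unproductive adducts revert to 3 and 6, and the whole mixture should drain through the faster matched closure into one enantiomer. The step needs O-regioselectivity (8- versus 6-prenyl), secured by the silyl groups on the other two oxygens, and aldehyde chemoselectivity, secured because the formyl group of 3 is doubly ortho-substituted and non-enolisable and can act only as the aldol acceptor, while its silyloxy groups donate less than alkoxy groups and keep C4 electrophilic.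

**Step 6**
Reactants: 9 (2R)-5,7-bis(tert-butyldimethylsilyloxy)-2-[3-(tert-butyldimethylsilyloxy)-5-methoxyphenyl]-8-(3-methylbut-2-en-1-yl)-2H-chromene-3-carbaldehyde
Product: 11 (2S,3RS)-5,7-bis(tert-butyldimethylsilyloxy)-2-[3-(tert-butyldimethylsilyloxy)-5-methoxyphenyl]-8-(3-methylbut-2-en-1-yl)chromane-3-carbaldehyde, via triethylsilyl enol ether 10 (not isolated)
Conditions: Et3SiH (1.5 equiv), RhCl(PPh3)3 (2 mol %), PhH, 50 °C, dark; then AcOH/THF/H2O, 0 °C to rt
Reagents that add atoms: triethylsilane, CC[SiH](CC)CC (its SiEt3 group stays only in 10; 11 keeps only the hydride)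
Why: Rhodium-catalysed 1,4-hydrosilylation of an enal with a monohydrosilane, a reaction type known to spare isolated trisubstituted alkenes, puts H on C4 and Si on oxygen, so the neutral enol ether 10 never becomes a free enolate that could expel O1 from C2, and mild acid hydrolysis should give 11 as a C3 epimer mixture that does not matter because C3 ends as CH2.

**Step 7**
Reactants: 11 (2S,3RS)-5,7-bis(tert-butyldimethylsilyloxy)-2-[3-(tert-butyldimethylsilyloxy)-5-methoxyphenyl]-8-(3-methylbut-2-en-1-yl)chromane-3-carbaldehyde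
Product: 12 (2S)-5,7-bis(tert-butyldimethylsilyloxy)-2-[3-(tert-butyldimethylsilyloxy)-5-methoxyphenyl]-8-(3-methylbut-2-en-1-yl)chromane
Conditions: RhCl(PPh3)3 (1.1 equiv), degassed PhMe, 110 °C
Reagents that add atoms: none
Why: Tsuji–Wilkinson decarbonylation (oxidative addition into the formyl C–H bond, CO extrusion, C–H reductive elimination) replaces CHO by H under neutral conditions and tolerates β-oxygen substituents as in aldoses, so it should erase the C3 stereocentre while leaving C2, the prenyl group and the silyl ethers untouched.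

**Step 8**
Reactants: 12 (2S)-5,7-bis(tert-butyldimethylsilyloxy)-2-[3-(tert-butyldimethylsilyloxy)-5-methoxyphenyl]-8-(3-methylbut-2-en-1-yl)chromane
Product: 13 (2S)-2-(3-hydroxy-5-methoxyphenyl)-8-(3-methylbut-2-en-1-yl)chromane-5,7-diol (target)
Conditions: TBAF (3.3 equiv), AcOH (3.3 equiv), THF, 0 °C, Ar
Reagents that add atoms: none
Why: Fluoride cleavage of the three aryl silyl ethers, buffered with acetic acid, avoids both the acid that would cyclise the 7-OH onto the prenyl group and free phenoxides that oxidise in air, and it does not touch C2, whose meta-oxygenated aryl group offers no quinone-methide epimerisation path.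

**Compound list**
1 | 2,4,6-trihydroxybenzaldehyde | O=Cc1c(O)cc(O)cc1O | starting material
2 | 2,4,6-trihydroxy-3-(3-methylbut-2-en-1-yl)benzaldehyde | O=Cc1c(O)cc(O)c(CC=C(C)C)c1O | intermediate
3 | 4,6-bis(tert-butyldimethylsilyloxy)-2-hydroxy-3-(3-methylbut-2-en-1-yl)benzaldehyde | O=Cc1c(O[Si](C)(C)C(C)(C)C)cc(O[Si](C)(C)C(C)(C)C)c(CC=C(C)C)c1O | intermediate
4 | 3-hydroxy-5-methoxybenzaldehyde | COc1cc(O)cc(C=O)c1 | starting material
5 | 3-(tert-butyldimethylsilyloxy)-5-methoxybenzaldehyde | COc1cc(O[Si](C)(C)C(C)(C)C)cc(C=O)c1 | intermediate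
6 | (E)-3-[3-(tert-butyldimethylsilyloxy)-5-methoxyphenyl]prop-2-enal | COc1cc(O[Si](C)(C)C(C)(C)C)cc(/C=C/C=O)c1 | intermediate
7 | oxa-Michael adduct, 4,6-bis(silyloxy)-2-{(1S)-1-[3-(silyloxy)-5-methoxyphenyl]-3-oxopropoxy}-3-prenylbenzaldehyde (silyl = TBS; drawn catalyst-free, present in the flask as the catalyst enamine at C3) | COc1cc(O[Si](C)(C)C(C)(C)C)cc([C@@H](Oc2c(C=O)c(O[Si](C)(C)C(C)(C)C)cc(O[Si](C)(C)C(C)(C)C)c2CC=C(C)C)CC=O)c1 | intermediate (not isolated)
8 | aldol adduct, (2S)-4-hydroxy-5,7-bis(TBS-oxy)-2-[3-(TBS-oxy)-5-methoxyphenyl]-8-prenylchromane-3-carbaldehyde (C3 and C4 undefined; drawn catalyst-free) | COc1cc(O[Si](C)(C)C(C)(C)C)cc([C@@H]2C(C=O)C(O)c3c(O[Si](C)(C)C(C)(C)C)cc(O[Si](C)(C)C(C)(C)C)c(CC=C(C)C)c3O2)c1 | intermediate (not isolated)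
9 | (2R)-5,7-bis(TBS-oxy)-2-[3-(TBS-oxy)-5-methoxyphenyl]-8-prenyl-2H-chromene-3-carbaldehyde | COc1cc(O[Si](C)(C)C(C)(C)C)cc([C@@H]2C(C=O)=Cc3c(O[Si](C)(C)C(C)(C)C)cc(O[Si](C)(C)C(C)(C)C)c(CC=C(C)C)c3O2)c1 | intermediate
10 | (2R)-5,7-bis(TBS-oxy)-2-[3-(TBS-oxy)-5-methoxyphenyl]-8-prenyl-3-[(triethylsilyloxy)methylidene]chromane (E/Z undefined) | COc1cc(O[Si](C)(C)C(C)(C)C)cc([C@@H]2C(=CO[Si](CC)(CC)CC)Cc3c(O[Si](C)(C)C(C)(C)C)cc(O[Si](C)(C)C(C)(C)C)c(CC=C(C)C)c3O2)c1 | intermediate (not isolated)
11 | (2S,3RS)-5,7-bis(TBS-oxy)-2-[3-(TBS-oxy)-5-methoxyphenyl]-8-prenylchromane-3-carbaldehyde (C3 epimer mixture) | COc1cc(O[Si](C)(C)C(C)(C)C)cc([C@@H]2C(C=O)Cc3c(O[Si](C)(C)C(C)(C)C)cc(O[Si](C)(C)C(C)(C)C)c(CC=C(C)C)c3O2)c1 | intermediate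
12 | (2S)-5,7-bis(TBS-oxy)-2-[3-(TBS-oxy)-5-methoxyphenyl]-8-prenylchromane | COc1cc(O[Si](C)(C)C(C)(C)C)cc([C@@H]2CCc3c(O[Si](C)(C)C(C)(C)C)cc(O[Si](C)(C)C(C)(C)C)c(CC=C(C)C)c3O2)c1 | intermediate
13 | (2S)-2-(3-hydroxy-5-methoxyphenyl)-8-(3-methylbut-2-en-1-yl)chromane-5,7-diol | COc1cc(O)cc([C@@H]2CCc3c(O)cc(O)c(CC=C(C)C)c3O2)c1 | target

**Step count**
- Total step count: 8.
- Longest linear sequence: 6 steps (1, 2, 5, 6, 7, 8). The branch 3, 4, 5, 6, 7, 8 is equally long.

**Steps most likely to fail**

Step 5.
- What may go wrong: the aldol closure onto the electron-rich, doubly ortho-substituted formyl group may be too slow to drain the reversible oxa-Michael equilibrium. Uncatalysed background addition, or electrocyclic opening of the donor–acceptor chromene by light or heat, may erode the enantiomeric purity.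
- Scope of the fallback: it sets out from 3 and 6 and returns at 12, so steps 6 and 7 are no longer needed.
- Luche reduction of 6 should give the (E)-cinnamyl alcohol F1. Methyl chloroformate/pyridine should convert it to the methyl carbonate F2.
- Iridium-catalysed enantioselective allylic etherification of the sodium phenoxide of 3 with F2 should give the branched (S)-allyl aryl ether F3. The catalyst is [Ir(cod)Cl]2 with a BINOL-derived bis(1-phenylethyl)phosphoramidite, in the ligand antipode that delivers the S ether.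
- Wittig methylenation of the formyl group should give the styrene F4.
- Ring-closing metathesis with a second-generation ruthenium benzylidene catalyst (CH2Cl2, 40 °C) should join the same two carbons as C3=C4 in the (2S)-2H-chromene F5. The two terminal alkenes should react ahead of the trisubstituted prenyl group.
- Diimide (2-nitrobenzenesulfonyl hydrazide, Et3N, rt, dark) should reduce the cis-disubstituted ring alkene in preference to the prenyl group and deliver 12.

Step 7.
- What may go wrong: β-hydride or β-aryloxide elimination from the secondary alkyl–rhodium hydride, or thermal retro-oxa-Michael opening of the β-aryloxy aldehyde before CO is lost, with loss of material or of configuration at C2.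
- Scope of the fallback: it sets out from 11 and returns at 12.
- Pinnick oxidation (NaClO2, NaH2PO4, excess 2-methylbut-2-ene to shield the prenyl group) should give the chromane-3-carboxylic acid F6.
- Coupling with N-hydroxyphthalimide (DIC, cat. DMAP) should give the redox-active ester F7.
- Nickel-catalysed reductive decarboxylation should replace the carboxyl group by hydrogen through the C3 radical and give 12 (cat. NiCl2·6H2O/4,4'-di-tert-butyl-2,2'-bipyridine, Zn, PhSiH3, THF/DMF/i-PrOH, 40 °C).

Step 1.
- What may go wrong: competing O-alkylation, a second C-alkylation at C5, or geminal alkylation with dearomatisation, giving mixtures that are hard to separate.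
- Scope of the fallback: it sets out from 1 and returns at 3, bypassing 2 and the site-selection of step 2.
- Bis-silylation of 1 (TBSCl, 2 equiv) should give the 4,6-bis(silyloxy)salicylaldehyde F8. The two ortho OH groups are equivalent, so no site issue arises.
- Tsuji–Trost-type O-allylation of the remaining phenol (tert-butyl 2-methylbut-3-en-2-yl carbonate, cat. Pd(PPh3)4, THF) should give the 1,1-dimethylallyl aryl ether F9.
- Aromatic Claisen rearrangement (PhMe, 110 °C) should move the group to the only free ortho carbon. The allyl inversion turns 1,1-dimethylallyl into prenyl next to the liberated OH, giving 3.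

**Further compounds**
F1 | step 5 | (E)-3-[3-(tert-butyldimethylsilyloxy)-5-methoxyphenyl]prop-2-en-1-ol | COc1cc(O[Si](C)(C)C(C)(C)C)cc(/C=C/CO)c1
F2 | step 5 | (E)-3-[3-(tert-butyldimethylsilyloxy)-5-methoxyphenyl]prop-2-en-1-yl methyl carbonate | COC(=O)OC/C=C/c1cc(OC)cc(O[Si](C)(C)C(C)(C)C)c1
F3 | step 5 | 4,6-bis(TBS-oxy)-2-{(1S)-1-[3-(TBS-oxy)-5-methoxyphenyl]prop-2-en-1-yloxy}-3-prenylbenzaldehyde | COc1cc(O[Si](C)(C)C(C)(C)C)cc([C@@H](Oc2c(C=O)c(O[Si](C)(C)C(C)(C)C)cc(O[Si](C)(C)C(C)(C)C)c2CC=C(C)C)C=C)c1
F4 | step 5 | 1,5-bis(TBS-oxy)-3-{(1S)-1-[3-(TBS-oxy)-5-methoxyphenyl]prop-2-en-1-yloxy}-4-prenyl-2-vinylbenzene | COc1cc(O[Si](C)(C)C(C)(C)C)cc([C@@H](Oc2c(C=C)c(O[Si](C)(C)C(C)(C)C)cc(O[Si](C)(C)C(C)(C)C)c2CC=C(C)C)C=C)c1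
F5 | step 5 | (2S)-5,7-bis(TBS-oxy)-2-[3-(TBS-oxy)-5-methoxyphenyl]-8-prenyl-2H-chromene | COc1cc(O[Si](C)(C)C(C)(C)C)cc([C@@H]2C=Cc3c(O[Si](C)(C)C(C)(C)C)cc(O[Si](C)(C)C(C)(C)C)c(CC=C(C)C)c3O2)c1
F6 | step 7 | (2S,3RS)-5,7-bis(TBS-oxy)-2-[3-(TBS-oxy)-5-methoxyphenyl]-8-prenylchromane-3-carboxylic acid | COc1cc(O[Si](C)(C)C(C)(C)C)cc([C@@H]2C(C(=O)O)Cc3c(O[Si](C)(C)C(C)(C)C)cc(O[Si](C)(C)C(C)(C)C)c(CC=C(C)C)c3O2)c1
F7 | step 7 | N-phthalimidoyl ester of F6 | COc1cc(O[Si](C)(C)C(C)(C)C)cc([C@@H]2C(C(=O)ON4C(=O)c5ccccc5C4=O)Cc3c(O[Si](C)(C)C(C)(C)C)cc(O[Si](C)(C)C(C)(C)C)c(CC=C(C)C)c3O2)c1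
F8 | step 1 | 4,6-bis(tert-butyldimethylsilyloxy)-2-hydroxybenzaldehyde | O=Cc1c(O)cc(O[Si](C)(C)C(C)(C)C)cc1O[Si](C)(C)C(C)(C)C
F9 | step 1 | 4,6-bis(tert-butyldimethylsilyloxy)-2-(2-methylbut-3-en-2-yloxy)benzaldehyde | O=Cc1c(OC(C)(C)C=C)cc(O[Si](C)(C)C(C)(C)C)cc1O[Si](C)(C)C(C)(C)C
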